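The cyclohexene (C1 acyl-bearing, C2 bearing the stilbene aryl, C3=C4 with the methyl on C4, C5H2, C6 bearing the second resorcinol ring) is cut at C1–C2 and C3=C4. C1 is the α-carbon of the aryl ketone and C4 a latent methyl-ketone carbonyl, so an enantioenriched 4,6-diaryl enol δ-lactone carries C1, C6, C5 and C4. Methyllithium opens it to one regiodefined enolate tethered to the new methyl ketone; the enolate adds to an (E)-2-arylvinylphosphonium salt (C2, C3), and the ylide so formed closes the ring by intramolecular Wittig olefination, creating both bonds, the methyl branch and two stereocentres in one operation.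

Key step: step 9

Remarks on the chemistry:
- The ring numbering C1–C6 of the paragraph above is used in all steps.
- The sense of induction of the thiourea catalyst in step 2 is assumed; if the (R)-adduct formed, the pseudoenantiomeric quinidine-derived catalyst would be used.
- The five starting materials are taken as commercially available.

Step 1
Reactants: 1 1-[2,4-bis(benzyloxy)phenyl]ethan-1-one; 2 2,4-bis(benzyloxy)benzaldehyde
Product: 3 (2E)-1,3-bis[2,4-bis(benzyloxy)phenyl]prop-2-en-1-one
Conditions: KOH, EtOH/THF, rt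
Reagents that add atoms: none
Why: Claisen–Schmidt aldol condensation of the only enolisable ketone with a non-enolisable aldehyde, the E1cB loss of water giving the conjugated (E)-enone under thermodynamic control.

Step 2
Reactants: 3 (2E)-1,3-bis[2,4-bis(benzyloxy)phenyl]prop-2-en-1-one
Product: 4 dimethyl 2-{(1S)-1,3-bis[2,4-bis(benzyloxy)phenyl]-3-oxopropyl}propanedioate
Conditions: CH2(CO2Me)2, 1-[3,5-bis(trifluoromethyl)phenyl]-3-[(8S,9S)-6'-methoxycinchonan-9-yl]thiourea (10 mol %), toluene, rt to 40 °C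
Reagents that add atoms: dimethyl malonate, COC(=O)CC(=O)OC
Why: Organocatalytic asymmetric Michael addition in which the thiourea hydrogen-bonds the enone carbonyl and the quinuclidine nitrogen delivers the malonate to one enantiotopic face of the β-carbon, which sets the future C6 stereocentre.

Step 3
Reactants: 4 dimethyl 2-{(1S)-1,3-bis[2,4-bis(benzyloxy)phenyl]-3-oxopropyl}propanedioate
Product: 6 (3S)-3,5-bis[2,4-bis(benzyloxy)phenyl]-5-oxopentanoic acid, via malonic acid 5 (not isolated)
Conditions: LiOH, THF/MeOH/H2O, rt; aq. HCl to pH 2; then toluene/pyridine, 110 °C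
Reagents that add atoms: lithium hydroxide, [Li+].[OH-]
Why: Ester saponification followed by thermal decarboxylation of the malonic acid through a cyclic six-membered transition state; the stereocentre is β to both carbonyl groups and is not touched, and retro-Michael cleavage is disfavoured once the malonate is a carboxylate.

Step 4
Reactants: 6 (3S)-3,5-bis[2,4-bis(benzyloxy)phenyl]-5-oxopentanoic acid
Product: 7 (4R)-4,6-bis[2,4-bis(benzyloxy)phenyl]-3,4-dihydro-2H-pyran-2-one
Conditions: Ac2O, NaOAc (cat.), 100 °C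
Reagents that add atoms: none
Why: Enol lactonisation of a δ-keto acid, the mixed anhydride acylating the enol oxygen of the aryl ketone (enolisable on one side only) in a six-membered closure; the descriptor changes to R through a priority change only.

Step 5
Reactants: 8 5-bromo-2,4-dihydroxybenzaldehyde
Product: 9 2,4-bis(benzyloxy)-5-bromobenzaldehyde
Conditions: BnBr, K2CO3, DMF, 60 °C
Reagents that add atoms: benzyl bromide, BrCc1ccccc1
Why: Williamson ether synthesis on both phenoxides, the hydrogen-bonded 2-OH being alkylated under the warm polar conditions.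

Step 6
Reactants: 10 3,5-bis(benzyloxy)benzaldehyde
Product: 11 1,3-bis(benzyloxy)-5-ethenylbenzene
Conditions: Ph3PCH3Br, KOtBu, THF, 0 °C to rt
Reagents that add atoms: methyltriphenylphosphonium bromide, C[P+](c1ccccc1)(c1ccccc1)c1ccccc1.[Br-]
Why: Wittig methylenation of an aromatic aldehyde with the non-stabilised ylide.

Step 7
Reactants: 9 2,4-bis(benzyloxy)-5-bromobenzaldehyde; 11 1,3-bis(benzyloxy)-5-ethenylbenzene
Product: 12 2,4-bis(benzyloxy)-5-[(E)-2-[3,5-bis(benzyloxy)phenyl]ethenyl]benzaldehyde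
Conditions: Pd(OAc)2 (5 mol %), P(o-tol)3, NaOAc, DMA, 120 °C
Reagents that add atoms: none
Why: Mizoroki–Heck reaction; oxidative addition into the aryl bromide, syn insertion at the terminal styrene carbon and syn β-hydride elimination should give the (E)-stilbene.

Step 8
Reactants: 13 (trimethylsilylmethyl)triphenylphosphonium iodide; 12 2,4-bis(benzyloxy)-5-[(E)-2-[3,5-bis(benzyloxy)phenyl]ethenyl]benzaldehyde
Product: 15 triphenyl[(E)-2-{2,4-bis(benzyloxy)-5-[(E)-2-[3,5-bis(benzyloxy)phenyl]ethenyl]phenyl}ethenyl]phosphonium iodide, via silyl ylide 14 (not isolated)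
Conditions: n-BuLi, THF, −78 to 0 °C; then 12, −78 °C to rt; AcOH quench
Reagents that add atoms: none
Why: Peterson-type olefination of an α-silyl phosphonium ylide, whose adduct with the aldehyde loses trimethylsilanolate in preference to phosphine oxide and so should give the conjugated (E)-vinylphosphonium salt.

Step 9
Reactants: 7 (4R)-4,6-bis[2,4-bis(benzyloxy)phenyl]-3,4-dihydro-2H-pyran-2-one; 15 triphenyl[(E)-2-{2,4-bis(benzyloxy)-5-[(E)-2-[3,5-bis(benzyloxy)phenyl]ethenyl]phenyl}ethenyl]phosphonium iodide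
Product: 18 [(1S,2S,6R)-6-[2,4-bis(benzyloxy)phenyl]-2-{2,4-bis(benzyloxy)-5-[(E)-2-[3,5-bis(benzyloxy)phenyl]ethenyl]phenyl}-4-methylcyclohex-3-en-1-yl][2,4-bis(benzyloxy)phenyl]methanone, via lithium enolate 16 (not isolated), via phosphonium ylide 17 (not isolated)
Conditions: MeLi (1.0 equiv), THF, −78 °C; then 15 (1.1 equiv), THF/DMPU, −78 °C to rt; then DBU (20 mol %), rt
Reagents that add atoms: methyllithium, [Li]C
Why: MeLi adds once to the lactone carbonyl and the adduct collapses (first stage of a Fujimoto–Belleau reaction) to (Z)-enolate 16, the only enolate of the aryl ketone, with the methyl ketone unmasked at the other chain end. The α-carbon of 16 adds to the β-carbon of 15 (C1–C2 bond) to give ylide 17, whose carbanion attacks the methyl ketone in a 6-exo-trig closure; the oxaphosphetane then releases Ph3P=O and the C3=C4 double bond, so the closest known reaction type is the Michael addition/intramolecular Wittig annulation of vinylphosphonium salts (Schweizer annulation). C1 should form trans to the aryl group on C6 because the enolate reacts in its A(1,3)-minimised conformer (C6–H eclipsing the enolate C=C) on the face opposite that aryl group; as C1 is α to the ketone, the closing DBU equilibration secures the equatorial aroyl group in any case. C2 should form trans to the aroyl group because a (Z)-enolate and an (E)-acceptor prefer the open antiperiplanar transition state in which the C6 branch and the aryl group of 15 lie apart (anti adduct), which makes the two aryl groups cis and all three substituents equatorial. The step needs one regiodefined enolate (secured by the enol lactone), a single MeLi addition (one equivalent at −78 °C) and capture of 16 before proton transfer from the methyl ketone (DMPU, slight excess of 15).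

Step 10
Reactants: 18 [(1S,2S,6R)-6-[2,4-bis(benzyloxy)phenyl]-2-{2,4-bis(benzyloxy)-5-[(E)-2-[3,5-bis(benzyloxy)phenyl]ethenyl]phenyl}-4-methylcyclohex-3-en-1-yl][2,4-bis(benzyloxy)phenyl]methanone
Product: 19 [(1S,2S,6R)-6-(2,4-dihydroxyphenyl)-2-{2,4-dihydroxy-5-[(E)-2-(3,5-dihydroxyphenyl)ethenyl]phenyl}-4-methylcyclohex-3-en-1-yl](2,4-dihydroxyphenyl)methanone (CNP0327388.1)
Conditions: BCl3, pentamethylbenzene, CH2Cl2, −78 °C; MeOH quench at −78 °C
Reagents that add atoms: none
Why: Lewis-acid cleavage of aryl benzyl ethers, the benzyl cations being trapped by pentamethylbenzene (Friedel–Crafts scavenging) at a temperature at which the stilbene, the ring alkene and the ketone should stay intact; no stereocentre is touched and the C1 centre is already in its thermodynamic configuration.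

Compound list
1 | 1-[2,4-bis(benzyloxy)phenyl]ethan-1-one | CC(=O)c1ccc(OCc2ccccc2)cc1OCc1ccccc1 | starting material
2 | 2,4-bis(benzyloxy)benzaldehyde | O=Cc1ccc(OCc2ccccc2)cc1OCc1ccccc1 | starting material
3 | (2E)-1,3-bis[2,4-bis(benzyloxy)phenyl]prop-2-en-1-one | O=C(/C=C/c1ccc(OCc2ccccc2)cc1OCc1ccccc1)c1ccc(OCc2ccccc2)cc1OCc1ccccc1 | intermediate
4 | dimethyl 2-{(1S)-1,3-bis[2,4-bis(benzyloxy)phenyl]-3-oxopropyl}propanedioate | O=C(C[C@H](c1ccc(OCc2ccccc2)cc1OCc1ccccc1)C(C(=O)OC)C(=O)OC)c1ccc(OCc2ccccc2)cc1OCc1ccccc1 | intermediate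
5 | 2-{(1S)-1,3-bis[2,4-bis(benzyloxy)phenyl]-3-oxopropyl}propanedioic acid | O=C(C[C@H](c1ccc(OCc2ccccc2)cc1OCc1ccccc1)C(C(=O)O)C(=O)O)c1ccc(OCc2ccccc2)cc1OCc1ccccc1 | intermediate
6 | (3S)-3,5-bis[2,4-bis(benzyloxy)phenyl]-5-oxopentanoic acid | O=C(C[C@H](c1ccc(OCc2ccccc2)cc1OCc1ccccc1)CC(=O)O)c1ccc(OCc2ccccc2)cc1OCc1ccccc1 | intermediate
7 | (4R)-4,6-bis[2,4-bis(benzyloxy)phenyl]-3,4-dihydro-2H-pyran-2-one | O=C1C[C@@H](c2ccc(OCc3ccccc3)cc2OCc2ccccc2)C=C(c2ccc(OCc3ccccc3)cc2OCc2ccccc2)O1 | intermediate
8 | 5-bromo-2,4-dihydroxybenzaldehyde | O=Cc1cc(Br)c(O)cc1O | starting material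
9 | 2,4-bis(benzyloxy)-5-bromobenzaldehyde | O=Cc1cc(Br)c(OCc2ccccc2)cc1OCc1ccccc1 | intermediate
10 | 3,5-bis(benzyloxy)benzaldehyde | O=Cc1cc(OCc2ccccc2)cc(OCc2ccccc2)c1 | starting material
11 | 1,3-bis(benzyloxy)-5-ethenylbenzene | C=Cc1cc(OCc2ccccc2)cc(OCc2ccccc2)c1 | intermediate
12 | 2,4-bis(benzyloxy)-5-[(E)-2-[3,5-bis(benzyloxy)phenyl]ethenyl]benzaldehyde | O=Cc1cc(/C=C/c2cc(OCc3ccccc3)cc(OCc3ccccc3)c2)c(OCc2ccccc2)cc1OCc1ccccc1 | intermediate
13 | (trimethylsilylmethyl)triphenylphosphonium iodide | C[Si](C)(C)C[P+](c1ccccc1)(c1ccccc1)c1ccccc1.[I-] | starting material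
14 | triphenyl[(trimethylsilyl)methylidene]-λ5-phosphane (silyl ylide) | C[Si](C)(C)C=P(c1ccccc1)(c1ccccc1)c1ccccc1 | intermediate
15 | triphenyl[(E)-2-{2,4-bis(benzyloxy)-5-[(E)-2-[3,5-bis(benzyloxy)phenyl]ethenyl]phenyl}ethenyl]phosphonium iodide | [I-].c1ccc(cc1)[P+](c1ccccc1)(c1ccccc1)/C=C/c1cc(/C=C/c2cc(OCc3ccccc3)cc(OCc3ccccc3)c2)c(OCc2ccccc2)cc1OCc1ccccc1 | intermediate
16 | lithium (1Z,3R)-1,3-bis[2,4-bis(benzyloxy)phenyl]-5-oxohex-1-en-1-olate | [Li+].[O-]/C(c1ccc(OCc2ccccc2)cc1OCc1ccccc1)=C\[C@H](c1ccc(OCc2ccccc2)cc1OCc1ccccc1)CC(C)=O | intermediate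
17 | phosphonium ylide Ph3P=CH–CH(aryl)–CH(aroyl)–CH(aryl)–CH2–C(=O)CH3, the three stereocentres configured as in 18 | c1ccc(cc1)P(c1ccccc1)(c1ccccc1)=C[C@H](c1cc(/C=C/c2cc(OCc3ccccc3)cc(OCc3ccccc3)c2)c(OCc2ccccc2)cc1OCc1ccccc1)[C@@H](C(=O)c1ccc(OCc2ccccc2)cc1OCc1ccccc1)[C@H](c1ccc(OCc2ccccc2)cc1OCc1ccccc1)CC(C)=O | intermediate
18 | [(1S,2S,6R)-6-[2,4-bis(benzyloxy)phenyl]-2-{2,4-bis(benzyloxy)-5-[(E)-2-[3,5-bis(benzyloxy)phenyl]ethenyl]phenyl}-4-methylcyclohex-3-en-1-yl][2,4-bis(benzyloxy)phenyl]methanone | CC1=C[C@H](c2cc(/C=C/c3cc(OCc4ccccc4)cc(OCc4ccccc4)c3)c(OCc3ccccc3)cc2OCc2ccccc2)[C@@H](C(=O)c2ccc(OCc3ccccc3)cc2OCc2ccccc2)[C@H](c2ccc(OCc3ccccc3)cc2OCc2ccccc2)C1 | intermediate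
19 | [(1S,2S,6R)-6-(2,4-dihydroxyphenyl)-2-{2,4-dihydroxy-5-[(E)-2-(3,5-dihydroxyphenyl)ethenyl]phenyl}-4-methylcyclohex-3-en-1-yl](2,4-dihydroxyphenyl)methanone (CNP0327388.1) | CC1=C[C@H](c2cc(/C=C/c3cc(O)cc(O)c3)c(O)cc2O)[C@@H](C(=O)c2ccc(O)cc2O)[C@H](c2ccc(O)cc2O)C1 | target

Total step count: 10. Longest linear sequence: 6 steps (steps 1, 2, 3, 4, 9, 10).

Steps most likely to fail

Step 9. The donor-substituted vinylphosphonium salt may take up the enolate slowly. Proton transfer from the methyl ketone could then scramble the enolate and open the way to intramolecular aldol closure. Methyllithium may also add a second time to the liberated ketone, and facial selectivity at C2 may be poor, giving the ring diastereomer with the two aryl groups trans. The fallback changes the acceptor and the olefination manifold but keeps both bonds in one operation. Aldehyde 12 is converted by Horner–Wadsworth–Emmons reaction with diethyl [(1,3-benzothiazol-2-ylsulfonyl)methyl]phosphonate (NaH, THF) into 2-{[(E)-2-{2,4-bis(benzyloxy)-5-[(E)-2-[3,5-bis(benzyloxy)phenyl]ethenyl]phenyl}ethenyl]sulfonyl}-1,3-benzothiazole F1. Enolate 16, generated from 7 with MeLi as before, adds to the more electrophilic vinyl sulfone F1; the α-sulfonyl carbanion closes onto the methyl ketone and eliminates by Smiles rearrangement (Julia–Kocienski olefination). The fallback returns to the route at 18.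

Step 8. The silyl ylide adduct may partition toward Wittig loss of phosphine oxide (vinylsilane) instead of Peterson elimination, and the liberated silanolate may add to or deprotonate the vinylphosphonium salt. The fallback sets out from 12: Takai olefination (CrCl2, CHI3, THF) gives 1,5-bis(benzyloxy)-2-[(E)-2-[3,5-bis(benzyloxy)phenyl]ethenyl]-4-[(E)-2-iodoethenyl]benzene F2. Quaternisation of F2 with PPh3 under palladium catalysis (Pd(OAc)2, reduced in the flask to zerovalent palladium, toluene, 100 °C) forms the P–C bond with retention of alkene geometry and returns to the route at 15.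

Step 10. Eightfold Lewis-acid debenzylation may be incomplete. The acid set free on quench may drive cyclisation of an ortho-phenol onto the C3=C4 alkene, and benzyl cations may migrate onto the electron-rich rings. The fallback sets out from 18 and replaces Lewis-acid cleavage by reductive silyl exchange: Pd(OAc)2, Et3SiH, Et3N, CH2Cl2, rt should give the octakis(triethylsilyl) ether F3. Mild desilylation of F3 (HF·pyridine, THF, 0 °C) then returns to the route at 19.

Further compounds
F1 | step 9 | 2-{[(E)-2-{2,4-bis(benzyloxy)-5-[(E)-2-[3,5-bis(benzyloxy)phenyl]ethenyl]phenyl}ethenyl]sulfonyl}-1,3-benzothiazole | O=S(=O)(/C=C/c1cc(/C=C/c2cc(OCc3ccccc3)cc(OCc3ccccc3)c2)c(OCc2ccccc2)cc1OCc1ccccc1)c1nc2ccccc2s1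
F2 | step 8 | 1,5-bis(benzyloxy)-2-[(E)-2-[3,5-bis(benzyloxy)phenyl]ethenyl]-4-[(E)-2-iodoethenyl]benzene | I/C=C/c1cc(/C=C/c2cc(OCc3ccccc3)cc(OCc3ccccc3)c2)c(OCc2ccccc2)cc1OCc1ccccc1
F3 | step 10 | octakis(triethylsilyl) ether of 19, [(1S,2S,6R)-configured] | CC1=C[C@H](c2cc(/C=C/c3cc(O[Si](CC)(CC)CC)cc(O[Si](CC)(CC)CC)c3)c(O[Si](CC)(CC)CC)cc2O[Si](CC)(CC)CC)[C@@H](C(=O)c2ccc(O[Si](CC)(CC)CC)cc2O[Si](CC)(CC)CC)[C@H](c2ccc(O[Si](CC)(CC)CC)cc2O[Si](CC)(CC)CC)C1
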